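## Retrosynthetic overview

1. Target 9 ⇒ triol 7: both acetates are installed last, and the phenol is freed in the same flask by selective aminolysis of the aryl acetate.
2. 7 ⇒ β-hydroxy ketone 4: the C3 carbinol comes from a 1,3-syn boron-chelate reduction controlled by C5.
3. 4 ⇒ zingerone 1 + butanal 2: the C4–C5 bond and the C5 (R) centre come from a direct amine-catalysed (enamine) cross-aldol, which is the new step.
4. No ring is formed at any stage; the guaiacol ring arrives intact in 1.

Assumption: the octane chain is numbered from the benzylic carbon (C1) to the propyl terminus (C8), which makes the target the (3S,5R), 1,3-syn diacetate.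

Step 1 catalyst: (R)-N-[(R)-1-hydroxy-4-methyl-1,1-diphenylpentan-2-yl]pyrrolidine-2-carboxamide, SMILES O=C([C@H]1CCCN1)N[C@H](CC(C)C)C(O)(c1ccccc1)c1ccccc1. It is the amide of D-proline with the gem-diphenyl amino alcohol from D-leucine methyl ester (PhMgBr addition, amide coupling, N-deprotection).

## Route

Step 1
Reactants: 1 zingerone, 4-(4-hydroxy-3-methoxyphenyl)butan-2-one; 2 butanal
Product: 4 (R)-5-hydroxy-1-(4-hydroxy-3-methoxyphenyl)octan-3-one, via terminal enamine 3 (not isolated)
Conditions: (R)-N-[(R)-1-hydroxy-4-methyl-1,1-diphenylpentan-2-yl]pyrrolidine-2-carboxamide (15 mol%), PhCO2H (15 mol%), 1 (3 equiv, about 3 M), CHCl3, −20 °C; 2 (1 equiv) by syringe pump over 24 h, then 24 h; excess 1 recovered on silica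
Reagents that add atoms: none
Why: Proposed new method: a direct enamine cross-aldol that uses an unsymmetrical, phenol-bearing alkyl methyl ketone (in only threefold excess) as donor toward an enolisable α-unbranched aldehyde has not been demonstrated, but the pyrrolidine nitrogen should condense at the methyl side of 1 to give terminal enamine 3 (the internal enamine is disfavoured by allylic 1,3-strain), slow addition keeps free 2 scarce so that its self-aldol (second order in 2) is starved while the cross-addition (first order in 2) goes on, and the amide N–H and tertiary O–H of the D,D-catalyst hydrogen-bond the aldehyde oxygen in a Houk–List-type chair so that 3 attacks the si face of 2 and sets C5 as R before hydrolysis releases 4 in an addition that keeps every atom of 1 and 2; the closest known reaction type is the prolinamide-catalysed aldol of acetone or butanone with aldehydes.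

Step 2
Reactants: 4 (R)-5-hydroxy-1-(4-hydroxy-3-methoxyphenyl)octan-3-one
Product: 7 (3S,5R)-1-(4-hydroxy-3-methoxyphenyl)octane-3,5-diol, via diethylborinate chelate 5 (not isolated), via sodium borate diolate 6 (not isolated)
Conditions: Et2BOMe (2.2 equiv), THF/MeOH 4:1, −78 °C, 30 min; NaBH4 (2.5 equiv), −78 °C, 4 h; then MeOH, rt, co-evaporation with MeOH (×4)
Reagents that add atoms: none
Why: Narasaka–Prasad reduction: Et2BOMe exchanges onto the C5 hydroxyl and binds the C3 carbonyl to give half-chair chelate 5 with the propyl group pseudo-equatorial, external NaBH4 attacks axially through a chair-like transition state to 6, so the new C3 carbinol (S) is 1,3-syn to C5 (typically ≥95:5 dr), with the extra equivalent of borane covering the phenol and methanolysis stripping the boron.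

Step 3
Reactants: 7 (3S,5R)-1-(4-hydroxy-3-methoxyphenyl)octane-3,5-diol
Product: 9 (3S,5R)-1-(4-hydroxy-3-methoxyphenyl)octane-3,5-diyl diacetate, via triacetate 8 (not isolated)
Conditions: Ac2O (4 equiv), Et3N (5 equiv), 4-(dimethylamino)pyridine (5 mol%), CH2Cl2, 0 °C → rt, 2 h; then pyrrolidine (4 equiv), 0 °C → rt, 1–2 h; aq. NH4Cl work-up
Reagents that add atoms: acetic anhydride, CC(=O)OC(C)=O
Why: Nucleophile-catalysed acylation esterifies all three hydroxyls without touching either stereocentre, and pyrrolidine (after scavenging surplus Ac2O) then cleaves only the aryl acetate by chemoselective aminolysis, because phenoxide is a far better leaving group than a secondary alkoxide, so both alkyl acetates stay in place.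

## Compound list

1 | zingerone, 4-(4-hydroxy-3-methoxyphenyl)butan-2-one | CC(=O)CCc1ccc(O)c(OC)c1 | starting material
2 | butanal | CCCC=O | starting material
3 | terminal enamine of 1 on the catalyst nitrogen, (R)-1-[4-(4-hydroxy-3-methoxyphenyl)but-1-en-2-yl]-N-[(R)-1-hydroxy-4-methyl-1,1-diphenylpentan-2-yl]pyrrolidine-2-carboxamide | C=C(CCc1ccc(O)c(OC)c1)N1CCC[C@@H]1C(=O)N[C@H](CC(C)C)C(O)(c1ccccc1)c1ccccc1 | intermediate (not isolated)
4 | (R)-[4]-gingerol, (R)-5-hydroxy-1-(4-hydroxy-3-methoxyphenyl)octan-3-one | CCC[C@@H](O)CC(=O)CCc1ccc(O)c(OC)c1 | intermediate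
5 | (R)-1-(4-hydroxy-3-methoxyphenyl)-3-oxooctan-5-yl diethylborinate, boron chelated by the C3 carbonyl oxygen | CCC[C@@H](OB(CC)CC)CC(=O)CCc1ccc(O)c(OC)c1 | intermediate (not isolated)
6 | sodium (4S,6R)-2,2-diethyl-4-[2-(4-hydroxy-3-methoxyphenyl)ethyl]-6-propyl-1,3,2-dioxaborinan-2-uide (cis ring substituents) | CCC[C@@H]1C[C@H](CCc2ccc(O)c(OC)c2)O[B-](CC)(CC)O1.[Na+] | intermediate (not isolated)
7 | (3S,5R)-1-(4-hydroxy-3-methoxyphenyl)octane-3,5-diol (syn) | CCC[C@@H](O)C[C@@H](O)CCc1ccc(O)c(OC)c1 | intermediate
8 | (3S,5R)-1-(4-acetoxy-3-methoxyphenyl)octane-3,5-diyl diacetate | CCC[C@H](C[C@H](CCc1ccc(OC(C)=O)c(OC)c1)OC(C)=O)OC(C)=O | intermediate (not isolated)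
9 | (3S,5R)-1-(4-hydroxy-3-methoxyphenyl)octane-3,5-diyl diacetate | CCC[C@H](C[C@H](CCc1ccc(O)c(OC)c1)OC(C)=O)OC(C)=O | target

## Step count and risk

Total step count: 3. Longest linear sequence: 3 steps (1 + 2 → 4 → 7 → 9).

Steps most likely to fail, with step 1 the most exposed:

**Step 1 (the proposed new cross-aldol).** The risks are self-condensation of 2, dehydration of 4 to the enone, and insufficient regio- or enantioselectivity. The fallback uses known chemistry, sets out from 2 and comes back to the route at 4. The established proline-catalysed aldol of acetone with α-unbranched aldehydes is run with D-proline (30 mol%) in acetone/CHCl3 1:4 at rt. It gives (R)-4-hydroxyheptan-2-one F1 in modest yield and moderate ee. Its aldolate dianion, made with LiN(iPr)2 (2.2 equiv) in THF at −78 °C, is alkylated at the methyl terminus with commercial 4-(benzyloxy)-3-methoxybenzyl bromide. This gives (R)-1-[4-(benzyloxy)-3-methoxyphenyl]-5-hydroxyoctan-3-one F2. Hydrogenolysis (H2, 10% Pd on carbon, EtOAc) then frees the phenol and delivers 4.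

**Step 2 (syn reduction with a free phenol present).** The risk is that the phenol ties up boron, so chelation is incomplete and the dr erodes. The fallback sets out from 4 and comes back at 7. Only the phenol is silylated (tert-butyldimethylsilyl chloride, imidazole, CH2Cl2, 0 °C) to give (R)-1-{4-[(tert-butyldimethylsilyl)oxy]-3-methoxyphenyl}-5-hydroxyoctan-3-one F3, a substrate with a single free hydroxyl. The Et2BOMe/NaBH4 reduction then runs through the diethylborinate chelate F4 and the sodium borate diolate F5, neither isolated. It gives (3S,5R)-1-{4-[(tert-butyldimethylsilyl)oxy]-3-methoxyphenyl}octane-3,5-diol F6. Bu4NF buffered with AcOH in THF removes the silyl group and returns 7.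

**Step 3 (one-pot discrimination of aryl from alkyl acetate).** The risk is incomplete aryl-acetate cleavage or partial loss of an alkyl acetate. The fallback sets out from 7 and comes back at 9, replacing kinetic discrimination by orthogonal protection. The phenol alone is benzylated (BnBr, K2CO3, acetone, 56 °C) to give (3S,5R)-1-[4-(benzyloxy)-3-methoxyphenyl]octane-3,5-diol F7. Both carbinols are acetylated (Ac2O, pyridine, 4-(dimethylamino)pyridine) to give (3S,5R)-1-[4-(benzyloxy)-3-methoxyphenyl]octane-3,5-diyl diacetate F8. Hydrogenolysis (H2, 10% Pd on carbon, EtOAc) then gives 9 with both acetates untouched.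

## Further compounds

F1 | step 1 | (R)-4-hydroxyheptan-2-one | CCC[C@@H](O)CC(C)=O
F2 | step 1 | (R)-1-[4-(benzyloxy)-3-methoxyphenyl]-5-hydroxyoctan-3-one | CCC[C@@H](O)CC(=O)CCc1ccc(OCc2ccccc2)c(OC)c1
F3 | step 2 | (R)-1-{4-[(tert-butyldimethylsilyl)oxy]-3-methoxyphenyl}-5-hydroxyoctan-3-one | CCC[C@@H](O)CC(=O)CCc1ccc(O[Si](C)(C)C(C)(C)C)c(OC)c1
F4 | step 2 | (R)-1-{4-[(tert-butyldimethylsilyl)oxy]-3-methoxyphenyl}-3-oxooctan-5-yl diethylborinate (carbonyl-chelated) | CCC[C@@H](OB(CC)CC)CC(=O)CCc1ccc(O[Si](C)(C)C(C)(C)C)c(OC)c1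
F5 | step 2 | sodium (4S,6R)-4-(2-{4-[(tert-butyldimethylsilyl)oxy]-3-methoxyphenyl}ethyl)-2,2-diethyl-6-propyl-1,3,2-dioxaborinan-2-uide | CCC[C@@H]1C[C@H](CCc2ccc(O[Si](C)(C)C(C)(C)C)c(OC)c2)O[B-](CC)(CC)O1.[Na+]
F6 | step 2 | (3S,5R)-1-{4-[(tert-butyldimethylsilyl)oxy]-3-methoxyphenyl}octane-3,5-diol | CCC[C@@H](O)C[C@@H](O)CCc1ccc(O[Si](C)(C)C(C)(C)C)c(OC)c1
F7 | step 3 | (3S,5R)-1-[4-(benzyloxy)-3-methoxyphenyl]octane-3,5-diol | CCC[C@@H](O)C[C@@H](O)CCc1ccc(OCc2ccccc2)c(OC)c1
F8 | step 3 | (3S,5R)-1-[4-(benzyloxy)-3-methoxyphenyl]octane-3,5-diyl diacetate | CCC[C@H](C[C@H](CCc1ccc(OCc2ccccc2)c(OC)c1)OC(C)=O)OC(C)=O
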